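Four stirred flasks of constant volume take the same charge and differ in how it goes in and when it is warm. In the green run side product stands far below target, so we reckon that small term alone.

| setting | violet | amber | red | green | east | south-west | west | south |
|---|---|---|---|---|---|---|---|---|
| starting material | 0.050 M | 0.034 M | 0.075 M | 0.050 M | 0.050 M | 0.050 M | 0.050 M (fed, over 8.0 d) | 0.050 M |
| partner | 0.075 M | 0.075 M | 0.075 M | 0.075 M | 0.0750 M (fed, over 8.0 d) | 0.0750 M | 0.0750 M | 0.0750 M |
| second substrate | 0.25 M | 0.25 M | 0.25 M | 0.50 M | 0.250 M | 0.250 M | 0.250 M | 0.250 M |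
| temperature | 35 °C | 50 °C | 35 °C | 50 °C |  | 50 °C | 50 °C |  |
| remark | run made earlier | run made earlier | run made earlier | run made earlier | the addition at 30 °C, then warmed to 50 °C; the feed brings no volume worth counting | everything together at the start | all else is in the flask from the start; the feed brings no volume worth counting | everything together at the start at 30 °C, warmed to 50 °C at 8.0 d |
| time |  |  |  |  | 10 d | 10 d | 10 d | 10 d |

| run | time / d | side product / % | target / % | starting material / % |
|---|---|---|---|---|
| violet | 0.625 | 0.8 | 17.2 | 77.9 |
| violet | 1.67 | 1.4 | 36.0 | 51.9 |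
| violet | 4.00 | 1.3 | 54.2 | 26.7 |
| violet | 5.00 | 1.3 | 58.5 | 21.4 |
| violet | 8.00 | 2.3 | 64.7 | 11.9 |
| violet | 10.0 | 3.7 | 67.2 | 12.2 |
| violet | 12.0 | 2.6 | 68.0 | 7.9 |
| amber | 0.833 | 1.4 | 47.0 | 32.0 |
| amber | 1.67 | 1.8 | 58.3 | 18.2 |
| amber | 2.50 | 0.9 | 64.1 | 15.0 |
| amber | 3.00 | 3.6 | 66.2 | 13.3 |
| amber | 4.00 | 3.2 | 69.4 | 14.6 |
| amber | 5.00 | 5.5 | 71.2 | 12.5 |
| amber | 6.00 | 3.0 | 71.8 | 9.3 |
| red | 1.67 | 0.6 | 34.3 | 53.9 |
| red | 4.00 | 3.4 | 49.2 | 31.1 |
| red | 5.00 | 3.8 | 51.7 | 25.5 |
| red | 6.00 | 3.0 | 56.4 | 19.5 |
| red | 8.00 | 4.6 | 57.8 | 17.6 |
| red | 10.0 | 5.1 | 62.2 | 12.8 |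
| red | 12.0 | 4.1 | 62.5 | 11.5 |
| green | 0.500 | 1.5 | 33.8 | 46.1 |
| green | 0.833 | 0.1 | 43.5 | 35.1 |
| green | 1.67 | 1.7 | 53.4 | 18.7 |
| green | 3.00 | 3.9 | 59.3 | 15.8 |
| green | 6.00 | 7.5 | 63.9 | 15.0 |

(scatter of a reading: 1 percentage point)

- in percentages every species weighs as the starting material in it: one side product counts as two
- the analysis behind the earlier runs scatters by 1 percentage point, standard deviation

- which flask leads in amount of side product, in percent of the starting material charged ("all alike" within 1.5 percentage points) (east / south-west / west / south / all alike)
- how much side product is there at the end, in percent of the starting material charged: east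
- how much side product is there at the end, in percent of the starting material charged: south-west
- how much side product is there at the end, in percent of the starting material charged: west
- how much side product is there at the end, in percent of the starting material charged: south

In the green run the product of the starting-material and target fractions reads 0.0999 at 1.67 d and 0.0959 at 6.00 d, while side product climbs. We take as our rule, at 50 °C, that the daily gain, as a fraction of the charge, is a constant times [starting material][target] over the charge.

What must be known well? South-west scales the last green reading by time, so its scatter of 1 percentage point moves that flask by 1.7 points. The last violet reading stands in for the cold days, though at 35 °C against 30 °C, and moves south by 0.67 points, less than the margin. Second substrate is 0.50 M in green and 0.25 M in amber, and amber's last reading, put through the rule, gives 2.20 /M/d, with a scatter of about a third.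

From green's last reading the number, at 50 °C, is 2.61 /M/d: the side constant, the fractional gain per day per molar of charge and per unit of that product.

At green's product we reckon 12.5% for south-west. For west we assume that starting material and target both rise in step with the feed, so that their product averages a third of its full value during the feed, and we reckon 5.83%. For south we reckon 2.50% warm plus 1.73% cold, 4.23%, and we set east level with it. In our reckoning south-west leads.

The forecast names south-west, with 2.7% for east, 8% for south-west, 4.5% for west and 3.3% for south, lower than ours on south-west. Its ground: “It starts slowly and then grows almost linearly”.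

The flasks give south-west as leader, with 3.38% for east, 10.2% for south-west, 5.86% for west and 3.93% for south.

    starting material + partner → target (k = 1.90 × 10⁻⁴ /M/s, Ea = 70.0 kJ/mol)
    second substrate + partner → second product (k = 9.20 × 10⁻⁷ /M/s, Ea = 94.0 kJ/mol)
    partner → decomposed reagent (k = 3.20 × 10⁻⁶ /s, Ea = 119 kJ/mol)
    starting material + target → side product (k = 1.20 × 10⁻⁵ /M/s, Ea = 78.0 kJ/mol)
    starting material ⇌ dormant form (K = 0.920, k = 7.50 × 10⁻⁶ /s, Ea = 106 kJ/mol, ΔH = −31.0 kJ/mol)
    (constants at 50 °C)

South-west's end fractions, held over 10 d, with 2.61 /M/d give 10.5%. East's neighbour with 0.20 M of starting material has 0.375 equiv of partner and ends at 30.9% starting material and 28.1% target. Its days after warming reckon to 9.05%, and that neighbour holds 11.2% of side product at 10.0 d.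

All runs are simulated from invented constants; the scatter is artificial.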